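The chroman ring (O1, C2, C3, C4, C4a, C8a) is closed at C3–C4 by ring-closing olefin metathesis. The step exploits the unsubstituted C3H2–C4H2 link between the quaternary, O1-bound C2(CH3)2 and aromatic C4a: each terminus can be a vinyl group. The precursor, an aryl 1,1-dimethylallyl ether with an ortho vinyl group, loses ethene and is saturated in the same flask to give 2,2-dimethylchroman-6-carbaldehyde. This aldehyde is joined to an acetophenone whose (S)-dihydrobenzofuran comes from Shi epoxidation and 5-exo phenoxide opening; the (S)-carbinol follows from Juliá–Colonna epoxidation of the chalcone and reductive epoxide opening.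

Key step: step 3

Remark: the target SMILES is read as S at the carbinol carbon and S at C2 of the dihydrobenzofuran; all five starting materials are taken as catalogue compounds.

Step 1
Reactants: 1 3-bromo-4-fluorobenzaldehyde; 2 2-ethenyl-4,4,5,5-tetramethyl-1,3,2-dioxaborolane (vinylboronic acid pinacol ester)
Product: 3 3-ethenyl-4-fluorobenzaldehyde
Conditions: PdCl2(dppf) (dppf = 1,1'-bis(diphenylphosphino)ferrocene, 3 mol%), K2CO3, 1,4-dioxane/H2O, 80 °C
Reagents that add atoms: none
Why: Suzuki–Miyaura coupling, in which zerovalent palladium inserts only into the C–Br bond (C–F is inert) and transmetalation from the vinylboronate followed by reductive elimination should give the styrene with the aldehyde untouched.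

Step 2
Reactants: 3 3-ethenyl-4-fluorobenzaldehyde; 4 2-methylbut-3-en-2-ol
Product: 5 3-ethenyl-4-[(2-methylbut-3-en-2-yl)oxy]benzaldehyde
Conditions: NaH, DMF, 0 °C to 40 °C
Reagents that add atoms: none
Why: Nucleophilic aromatic substitution by addition–elimination, in which the para formyl group stabilises the Meisenheimer adduct and fluoride is the best leaving group, while the tertiary alkoxide has no carbinol hydrogen to reduce the aldehyde and adds to it only reversibly.

Step 3
Reactants: 5 3-ethenyl-4-[(2-methylbut-3-en-2-yl)oxy]benzaldehyde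
Product: 7 2,2-dimethyl-3,4-dihydro-2H-chromene-6-carbaldehyde, via 2,2-dimethyl-2H-chromene-6-carbaldehyde 6 (not isolated)
Conditions: second-generation Grubbs catalyst (H2IMes)(PCy3)Cl2Ru=CHPh (3 mol%), EtOAc (0.02 M), 40 °C; then 10% Pd/C, Ph2S (0.01 equiv), H2 (1 atm), rt, same flask
Reagents that add atoms: none
Why: Ring-closing olefin metathesis: the ruthenium alkylidene loads onto the unhindered aryl-bound vinyl group (the future C4), adds across the vinyl group of the 1,1-dimethylallyl ether (the future C3) to a ruthenacyclobutane, and cycloreversion forms C3=C4 while the two terminal CH2 groups leave as ethene. The closest known reaction type is the metathesis closure of 2-vinylphenyl allyl ethers to 2H-chromenes, followed here by heterogeneous olefin hydrogenation in the same flask. The six-membered ring O1–C2–C3–C4–C4a–C8a is closed by intramolecular [2+2] cycloaddition–cycloreversion onto the tethered alkene, which can only give the cis ring olefin. No stereocentre is formed. The step needs cyclisation to outrun cross-metathesis and the thermal aromatic Claisen rearrangement of the tertiary allyl aryl ether; the gem-dimethyl group at C2 blocks homodimerisation at its neighbouring olefin and turns the chain towards the ring (Thorpe–Ingold effect), and 40 °C is far below the Claisen onset. In the hydrogenation the sulfide-moderated Pd/C should reduce only the styrenic C3=C4 bond and leave the aryl aldehyde, and the quaternary C2 rules out double-bond migration.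

Step 4
Reactants: 8 1-(5-bromo-2,4-dihydroxyphenyl)ethan-1-one
Product: 9 4-acetyl-6-bromo-1,3-phenylene bis(2,2-dimethylpropanoate)
Conditions: PivCl, Et3N, DMAP (cat.), CH2Cl2, 0 °C to rt
Reagents that add atoms: pivaloyl chloride, CC(C)(C)C(Cl)=O
Why: DMAP-catalysed O-acylation masks both phenols as pivalates, which should withstand the cross-coupling and the basic oxidation that follow and shield the ring from phenol oxidation.

Step 5
Reactants: 9 4-acetyl-6-bromo-1,3-phenylene bis(2,2-dimethylpropanoate); 10 tributyl(3-methylbut-2-en-1-yl)stannane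
Product: 11 4-acetyl-6-(3-methylbut-2-en-1-yl)-1,3-phenylene bis(2,2-dimethylpropanoate)
Conditions: Pd(PPh3)4 (5 mol%), DMF, 95 °C
Reagents that add atoms: none
Why: Stille coupling, in which oxidative addition into the aryl C–Br bond, transmetalation of the allylic stannane and reductive elimination at the less substituted allyl terminus should give the linear prenyl arene under neutral conditions that spare the esters and the ketone.

Step 6
Reactants: 11 4-acetyl-6-(3-methylbut-2-en-1-yl)-1,3-phenylene bis(2,2-dimethylpropanoate)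
Product: 12 4-acetyl-6-{[(2R)-3,3-dimethyloxiran-2-yl]methyl}-1,3-phenylene bis(2,2-dimethylpropanoate)
Conditions: D-fructose-derived Shi ketone (30 mol%), Oxone (2KHSO5·KHSO4·K2SO4), K2CO3, Bu4NHSO4 (cat.), MeCN/CH2(OMe)2/aqueous Na2B4O7–Na2EDTA buffer, 0 °C
Reagents that add atoms: potassium peroxymonosulfate (active salt of Oxone), [K+].[O-]S(=O)(=O)OO
Why: Shi asymmetric epoxidation, in which the chiral dioxirane delivers oxygen through a spiro transition state to one face of the electron-rich trisubstituted olefin, for which the D-fructose-derived ketone is expected to give the (R)-epoxide under catalyst control while the acylated arene and the acetyl group are not oxidised.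

Step 7
Reactants: 12 4-acetyl-6-{[(2R)-3,3-dimethyloxiran-2-yl]methyl}-1,3-phenylene bis(2,2-dimethylpropanoate)
Product: 14 1-[(2S)-6-hydroxy-2-(2-hydroxypropan-2-yl)-2,3-dihydro-1-benzofuran-5-yl]ethan-1-one, via bisphenol epoxide 13 (not isolated)
Conditions: K2CO3, MeOH, rt to 45 °C
Reagents that add atoms: none
Why: Methanolysis of the two activated aryl pivalates releases the phenoxides, and the 4-phenoxide opens the epoxide by 5-exo-tet SN2 attack at the secondary carbon, so inversion turns the (R)-epoxide carbon into the (S)-C2 of the dihydrobenzofuran and leaves the tertiary alcohol (intramolecular epoxide opening under base, which disfavours the 6-endo path to a chromanol).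

Step 8
Reactants: 14 1-[(2S)-6-hydroxy-2-(2-hydroxypropan-2-yl)-2,3-dihydro-1-benzofuran-5-yl]ethan-1-one
Product: 15 1-[(2S)-2-(2-hydroxypropan-2-yl)-6-(prop-2-en-1-yloxy)-2,3-dihydro-1-benzofuran-5-yl]ethan-1-one
Conditions: allyl bromide, K2CO3, DMF, 50 °C
Reagents that add atoms: allyl bromide, C=CCBr
Why: Williamson ether synthesis, in which only the phenol is acidic enough for K2CO3, the tertiary alcohol does not react, and the allyl ether masks the chelated phenol against flavanone-type cyclisation in the enone chemistry to come.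

Step 9
Reactants: 15 1-[(2S)-2-(2-hydroxypropan-2-yl)-6-(prop-2-en-1-yloxy)-2,3-dihydro-1-benzofuran-5-yl]ethan-1-one; 7 2,2-dimethyl-3,4-dihydro-2H-chromene-6-carbaldehyde
Product: 17 (2E)-3-(2,2-dimethyl-3,4-dihydro-2H-chromen-6-yl)-1-[(2S)-2-(2-hydroxypropan-2-yl)-6-(prop-2-en-1-yloxy)-2,3-dihydro-1-benzofuran-5-yl]prop-2-en-1-one, via aldol adduct 16 (not isolated)
Conditions: KOH, EtOH, rt
Reagents that add atoms: none
Why: Claisen–Schmidt condensation, in which the methyl ketone is the only enolisable partner, the aldehyde cannot self-condense, and E1cB dehydration of the aldol adduct gives the conjugated (E)-enone.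

Step 10
Reactants: 17 O-allyl (E)-chalcone
Product: 18 [(2S,3R)-3-(2,2-dimethyl-3,4-dihydro-2H-chromen-6-yl)oxiran-2-yl][(2S)-2-(2-hydroxypropan-2-yl)-6-(prop-2-en-1-yloxy)-2,3-dihydro-1-benzofuran-5-yl]methanone
Conditions: poly-D-leucine, urea–H2O2, DBU, THF, rt
Reagents that add atoms: urea–hydrogen peroxide, NC(N)=O.OO
Why: Juliá–Colonna epoxidation (Weitz–Scheffer conjugate addition of hydroperoxide inside the helical polypeptide), in which poly-D-leucine, the mirror image of the poly-L-leucine that gives (2R,3S)-epoxy chalcones, should give the trans (2S,3R)-epoxy ketone under catalyst control, while the remote ring stereocentre and the isolated allyl group play no part.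

Step 11
Reactants: 18 (2S,3R)-epoxy ketone
Product: 20 (3S)-3-(2,2-dimethyl-3,4-dihydro-2H-chromen-6-yl)-3-hydroxy-1-[(2S)-2-(2-hydroxypropan-2-yl)-6-(prop-2-en-1-yloxy)-2,3-dihydro-1-benzofuran-5-yl]propan-1-one, via alpha-phenylselanyl aldol 19 (not isolated)
Conditions: (PhSe)2, NaBH4, EtOH, rt; then AcOH, 18, 0 °C to rt
Reagents that add atoms: none
Why: Selenolate-mediated reductive opening of an α,β-epoxy ketone, in which PhSe– opens the epoxide at Cα by SN2 and a second selenolate removes selenium to leave the enol, so the Cβ–O bond is never broken and the (3R)-epoxide carbon becomes the (3S)-carbinol (the descriptor changes only because the CIP ranks change).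

Step 12
Reactants: 20 O-allyl (3S)-β-hydroxy ketone
Product: 21 (3S)-3-(2,2-dimethyl-3,4-dihydro-2H-chromen-6-yl)-3-hydroxy-1-[(2S)-6-hydroxy-2-(2-hydroxypropan-2-yl)-2,3-dihydro-1-benzofuran-5-yl]propan-1-one
Conditions: Pd(PPh3)4 (5 mol%), morpholine, THF, rt
Reagents that add atoms: none
Why: Tsuji–Trost deallylation, in which zerovalent palladium ionises the allyl aryl ether to a π-allyl complex that morpholine captures, freeing the phenol under near-neutral conditions that should spare the benzylic β-hydroxy ketone from dehydration or retro-aldol cleavage.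

Compound list
1 | 3-bromo-4-fluorobenzaldehyde | O=Cc1ccc(F)c(Br)c1 | starting material
2 | 2-ethenyl-4,4,5,5-tetramethyl-1,3,2-dioxaborolane | C=CB1OC(C)(C)C(C)(C)O1 | starting material
3 | 3-ethenyl-4-fluorobenzaldehyde | O=Cc1ccc(F)c(C=C)c1 | intermediate
4 | 2-methylbut-3-en-2-ol | CC(C)(O)C=C | starting material
5 | 3-ethenyl-4-[(2-methylbut-3-en-2-yl)oxy]benzaldehyde | O=Cc1ccc(OC(C)(C)C=C)c(C=C)c1 | intermediate
6 | 2,2-dimethyl-2H-chromene-6-carbaldehyde (not isolated) | O=Cc1ccc2OC(C)(C)C=Cc2c1 | intermediate
7 | 2,2-dimethyl-3,4-dihydro-2H-chromene-6-carbaldehyde | O=Cc1ccc2OC(C)(C)CCc2c1 | intermediate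
8 | 1-(5-bromo-2,4-dihydroxyphenyl)ethan-1-one | CC(=O)c1cc(Br)c(O)cc1O | starting material
9 | 4-acetyl-6-bromo-1,3-phenylene bis(2,2-dimethylpropanoate) | CC(=O)c1cc(Br)c(OC(=O)C(C)(C)C)cc1OC(=O)C(C)(C)C | intermediate
10 | tributyl(3-methylbut-2-en-1-yl)stannane | CCCC[Sn](CCCC)(CCCC)CC=C(C)C | starting material
11 | 4-acetyl-6-(3-methylbut-2-en-1-yl)-1,3-phenylene bis(2,2-dimethylpropanoate) | CC(=O)c1cc(CC=C(C)C)c(OC(=O)C(C)(C)C)cc1OC(=O)C(C)(C)C | intermediate
12 | 4-acetyl-6-{[(2R)-3,3-dimethyloxiran-2-yl]methyl}-1,3-phenylene bis(2,2-dimethylpropanoate) | CC(=O)c1cc(C[C@H]2OC2(C)C)c(OC(=O)C(C)(C)C)cc1OC(=O)C(C)(C)C | intermediate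
13 | 1-(5-{[(2R)-3,3-dimethyloxiran-2-yl]methyl}-2,4-dihydroxyphenyl)ethan-1-one (bisphenol epoxide, present as phenoxide, not isolated) | CC(=O)c1cc(C[C@H]2OC2(C)C)c(O)cc1O | intermediate
14 | 1-[(2S)-6-hydroxy-2-(2-hydroxypropan-2-yl)-2,3-dihydro-1-benzofuran-5-yl]ethan-1-one | CC(=O)c1cc2c(cc1O)O[C@H](C(C)(C)O)C2 | intermediate
15 | 1-[(2S)-2-(2-hydroxypropan-2-yl)-6-(prop-2-en-1-yloxy)-2,3-dihydro-1-benzofuran-5-yl]ethan-1-one | CC(=O)c1cc2c(cc1OCC=C)O[C@H](C(C)(C)O)C2 | intermediate
16 | 3-(2,2-dimethyl-3,4-dihydro-2H-chromen-6-yl)-3-hydroxy-1-[(2S)-2-(2-hydroxypropan-2-yl)-6-(prop-2-en-1-yloxy)-2,3-dihydro-1-benzofuran-5-yl]propan-1-one (aldol adduct, both C3 epimers, not isolated) | CC1(C)CCc2cc(C(O)CC(=O)c3cc4c(cc3OCC=C)O[C@H](C(C)(C)O)C4)ccc2O1 | intermediate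
17 | (2E)-3-(2,2-dimethyl-3,4-dihydro-2H-chromen-6-yl)-1-[(2S)-2-(2-hydroxypropan-2-yl)-6-(prop-2-en-1-yloxy)-2,3-dihydro-1-benzofuran-5-yl]prop-2-en-1-one | CC1(C)CCc2cc(/C=C/C(=O)c3cc4c(cc3OCC=C)O[C@H](C(C)(C)O)C4)ccc2O1 | intermediate
18 | [(2S,3R)-3-(2,2-dimethyl-3,4-dihydro-2H-chromen-6-yl)oxiran-2-yl][(2S)-2-(2-hydroxypropan-2-yl)-6-(prop-2-en-1-yloxy)-2,3-dihydro-1-benzofuran-5-yl]methanone | O=C([C@H]1O[C@@H]1c1ccc2OC(C)(C)CCc2c1)c1cc2c(cc1OCC=C)O[C@H](C(C)(C)O)C2 | intermediate
19 | (2R,3R)-3-(2,2-dimethyl-3,4-dihydro-2H-chromen-6-yl)-3-hydroxy-1-[(2S)-2-(2-hydroxypropan-2-yl)-6-(prop-2-en-1-yloxy)-2,3-dihydro-1-benzofuran-5-yl]-2-(phenylselanyl)propan-1-one (not isolated) | O=C([C@H]([Se]c1ccccc1)[C@H](O)c1ccc2OC(C)(C)CCc2c1)c1cc2c(cc1OCC=C)O[C@H](C(C)(C)O)C2 | intermediate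
20 | (3S)-3-(2,2-dimethyl-3,4-dihydro-2H-chromen-6-yl)-3-hydroxy-1-[(2S)-2-(2-hydroxypropan-2-yl)-6-(prop-2-en-1-yloxy)-2,3-dihydro-1-benzofuran-5-yl]propan-1-one | CC1(C)CCc2cc([C@@H](O)CC(=O)c3cc4c(cc3OCC=C)O[C@H](C(C)(C)O)C4)ccc2O1 | intermediate
21 | (3S)-3-(2,2-dimethyl-3,4-dihydro-2H-chromen-6-yl)-3-hydroxy-1-[(2S)-6-hydroxy-2-(2-hydroxypropan-2-yl)-2,3-dihydro-1-benzofuran-5-yl]propan-1-one | CC1(C)CCc2cc([C@@H](O)CC(=O)c3cc4c(cc3O)O[C@H](C(C)(C)O)C4)ccc2O1 | target

Total steps: 12
Longest linear sequence: 9 steps (8 to 21, steps 4 to 12); the aldehyde branch (1 to 7) has 3 steps.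

Steps most likely to fail

Step 10. The risk is poor facial discrimination and slow hydroperoxide addition, because the ortho allyloxy group twists the aryl ketone out of the geometry the polypeptide recognises and both aryl rings are electron-rich. The fallback sets out from 17 and comes back at 20. Conjugate borylation of 17 with B2pin2 under CuCl, NaOt-Bu and (R)-1-[(S)-2-(diphenylphosphino)ferrocenyl]ethyldicyclohexylphosphine in THF/MeOH should give (3S)-3-(2,2-dimethyl-3,4-dihydro-2H-chromen-6-yl)-1-[(2S)-2-(2-hydroxypropan-2-yl)-6-(prop-2-en-1-yloxy)-2,3-dihydro-1-benzofuran-5-yl]-3-(4,4,5,5-tetramethyl-1,3,2-dioxaborolan-2-yl)propan-1-one F1. The ligand antipode would be fixed by a trial run so that boron enters the face leading to the 3S centre. Oxidation of the C–B bond with NaBO3·4H2O in THF/H2O proceeds with retention and returns to 20, so step 11 is no longer needed.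

Step 2. The risk is attack of the hindered alkoxide at the formyl group (hemiacetal formation and hydride-transfer redox) competing with slow substitution beside the vinyl group. The fallback sets out from 3 and comes back at 5. The fluoride is displaced by the primary alkoxide of 2-(methanesulfonyl)ethanol (NaH, DMF) to give 3-ethenyl-4-[2-(methanesulfonyl)ethoxy]benzaldehyde F2. In the same flask this loses ethenyl methyl sulfone by base-induced β-elimination to give 3-ethenyl-4-hydroxybenzaldehyde F3. The tertiary C–O bond is then formed at carbon by Tsuji–Trost O-alkylation with tert-butyl 2-methylbut-3-en-2-yl carbonate (Pd(PPh3)4, THF, 0 °C), in which the phenoxide should attack the more substituted terminus of the π-allyl complex, returning to 5.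

Step 5. The risk is allylic transposition during tin-to-palladium transfer, which would place the branched 2-methylbut-3-en-2-yl group on the ring, together with slow oxidative addition at the bromide flanked by a pivalate. The fallback sets out from 9 and comes back at 11. Stille coupling with allyltributylstannane (Pd(PPh3)4, toluene, 100 °C), where transposition is degenerate, should give 4-acetyl-6-(prop-2-en-1-yl)-1,3-phenylene bis(2,2-dimethylpropanoate) F4. Cross-metathesis with excess 2-methylbut-2-ene (second-generation Grubbs catalyst, CH2Cl2, 40 °C) then converts the allyl group into the prenyl group of 11.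

Further compounds
F1 | step 10 | (3S)-3-(2,2-dimethyl-3,4-dihydro-2H-chromen-6-yl)-1-[(2S)-2-(2-hydroxypropan-2-yl)-6-(prop-2-en-1-yloxy)-2,3-dihydro-1-benzofuran-5-yl]-3-(4,4,5,5-tetramethyl-1,3,2-dioxaborolan-2-yl)propan-1-one | CC1(C)CCc2cc([C@@H](B3OC(C)(C)C(C)(C)O3)CC(=O)c3cc4c(cc3OCC=C)O[C@H](C(C)(C)O)C4)ccc2O1
F2 | step 2 | 3-ethenyl-4-[2-(methanesulfonyl)ethoxy]benzaldehyde | CS(=O)(=O)CCOc1ccc(C=O)cc1C=C
F3 | step 2 | 3-ethenyl-4-hydroxybenzaldehyde | O=Cc1ccc(O)c(C=C)c1
F4 | step 5 | 4-acetyl-6-(prop-2-en-1-yl)-1,3-phenylene bis(2,2-dimethylpropanoate) | CC(=O)c1cc(CC=C)c(OC(=O)C(C)(C)C)cc1OC(=O)C(C)(C)C
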